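At partition balance 47.6 % of the J.Q and D together stands in the first phase, where G and L are made.

    Q ⇌ E, rate k1*([Q] - [E]/K1) per volume of the first phase (K1 = 0.60, k1 = 0.27 h⁻¹)
    J + Q → J.Q (k2 = 0.72 M⁻¹ h⁻¹)
    J.Q ⇌ D, rate k3*([J.Q] - [D]/K3) per volume of the first phase (K3 = 1.1, k3 = 0.24 h⁻¹)
    J.Q → G (k4 = 0.064 h⁻¹)
    J.Q → L (k5 = 0.093 h⁻¹)

J 0.54 M; E 3.00 equiv; time 10 h; volume of the second phase over the first 1.0

* the J.Q and D together standing at 10 h, as a percentage of the J charged
* part of the J charged that has reacted at 10 h

**Pool exit.** Call J.Q and D together the pool; in this flask its drain from the first phase is 0.157 h⁻¹, so at balance it would leave at 0.0748 h⁻¹. But D lags behind a draining first phase, and you correct for that with the rates summed, 0.615 h⁻¹: the pool exit rate, the smaller decay constant of the coupled J.Q and D balance, is 0.0619 h⁻¹, slower than the figure at balance.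

**Hand value.** Counting the J as consumed, [Q] levels at 0.675 M after a filling time of 1.39 h, and J then decays pseudo-first-order, giving cv, the part of the J charged that has reacted at 10 h, of 98.5 %. By this reckoning the pool is born on average at 3.45 h, and 80.6 % of it survives the fast early loss into the slow decline, so I commit to y, the pool at 10 h as a percentage of the J charged, of 53.8 %.

**Three settings.** Time: reading at twice the time takes my y down by 25 percentage points. E: doubling it brings the birth forward by 1.23 h, which lowers y by 4 points. J: doubling it at the same equivalents brings the birth forward by 1.03 h, lowering y by 3.3 points.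

**Result.** The forecast gives 52 % for y and 98.8 % for cv, with the pool that “decays slowly at about 0.06 per hour”. This flask gives 52.0 % for y and 98.7 % for cv, against my 53.8 % and 98.5 %, and the settings, each moved alone by the same factor up or down, rank by their largest move of y as time (8.5 points), then E (1.3 points), then J (0.98 points).

**Fill and drain.** In this flask half of the turnover of J + Q into J.Q up to the asked time is done by 2.29 h, and the pool's half-life at the pool exit rate is 11.2 h, longer by a factor of 4.89. At 10 h this flask has 1.3 % of the J left and the pool stands at 52.0 % of the J charged.

**Second flask.** Left until 40 h, the same flask should carry a pool of 8.12 % of the J charged at the pool exit rate, and it computes to 8.18 %.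

The numbers of this flask are invented; the run is a simulation.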